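Ring B of the cis-fused decalin (labdane numbering: C10 angular, C5 fusion CH, C8 methyl-bearing, C9 chain-bearing) is disconnected to ring A alone. One enantioselective Diels–Alder reaction joins the C10=C5 alkene of 2,4,4-trimethylcyclohex-2-enone to the C6=C7–C8=C9 diene of an (E)-6-methylocta-5,7-dienyl silyl ether, making C5–C6 and C9–C10 at once. Suprafacial addition to the ring alkene gives the cis fusion (5-H syn to 10-CH3) directly and sets both stereocentres. The activating C1 ketone is then erased, the ring-B alkene moved to the tetrasubstituted C8=C9 position, and the dienyl butenolide added by crossed aldol condensation and 1,2-reduction.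

Key step: step 4

Assumption: the (S)-oxazaborolidine–AlBr3 catalyst is taken to expose the face of enone 4 that leads to the required enantiomer; if induction on this α-methyl enone runs the other way, the (R)-catalyst from (R)-diphenylprolinol is used with no other change.

Assumption: 5-[(tert-butyldimethylsilyl)oxy]pentanal (5) and the boronate enal 15 are treated as catalogue compounds.

Step 1
Reactants: 1 isobutyraldehyde; 2 ethyl vinyl ketone (pent-1-en-3-one)
Product: 4 2,4,4-trimethylcyclohex-2-en-1-one, via 2,2-dimethyl-5-oxoheptanal 3 (not isolated)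
Conditions: cat. H2SO4, neat, 45 → 60 °C; then PhMe, reflux (Dean–Stark)
Reagents that add atoms: none
Why: Acid-catalysed Michael addition of the aldehyde to the vinyl ketone followed by intramolecular aldol condensation at the ketone CH2 (Robinson-type annulation) is the standard one-pot entry to 4,4-dimethylcyclohexenones and should give the 2-methyl enone here.

Step 2
Reactants: 5 5-[(tert-butyldimethylsilyl)oxy]pentanal; 6 2-(triphenylphosphoranylidene)propanal
Product: 7 (2E)-7-[(tert-butyldimethylsilyl)oxy]-2-methylhept-2-enal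
Conditions: PhMe, 90 °C
Reagents that add atoms: none
Why: Wittig olefination with the formyl-stabilised ylide should attack only the saturated aldehyde and give the (E)-trisubstituted enal.

Step 3
Reactants: 7
Product: 8 tert-butyldimethyl{[(5E)-6-methylocta-5,7-dien-1-yl]oxy}silane
Conditions: Ph3PCH3Br, n-BuLi, THF, 0 °C → rt
Reagents that add atoms: methyltriphenylphosphonium bromide, C[P+](c1ccccc1)(c1ccccc1)c1ccccc1.[Br-]
Why: Wittig methylenation of the enal carbonyl should leave the (E)-trisubstituted alkene untouched and give the 1,2-disubstituted diene.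

Step 4
Reactants: 4; 8
Product: 9 (4a-H/8-H/8a-CH3 all syn)-8-{4-[(tert-butyldimethylsilyl)oxy]butyl}-4,4,7,8a-tetramethyl-3,4,4a,5,8,8a-hexahydronaphthalen-1(2H)-one
Conditions: (S)-diphenylprolinol-derived B-(o-tolyl)oxazaborolidine (20 mol%), AlBr3 (16 mol%), CH2Cl2, −40 → 0 °C, 8 (1.5 equiv)
Reagents that add atoms: none
Why: The AlBr3-activated oxazaborolidinium binds the C1 carbonyl and lowers the LUMO of the C10=C5 alkene, which should undergo a concerted, asynchronous normal-demand [4+2] cycloaddition with the s-cis diene, C5–C6 forming ahead of C9–C10. The closest known reactions are the chiral oxazaborolidinium-catalysed Diels–Alder reactions of cyclic enones and the AlCl3-promoted additions of dienes to 2-methylcyclohex-2-enones that give cis-decalones with an angular methyl group. Ring B is closed as a six-membered ring by intermolecular [4+2] annulation onto the ring A alkene, suprafacial on both partners. The cis relation of 5-H and 10-CH3 follows from syn addition to the ring alkene, their absolute configuration from the catalyst, whose aryl group blocks one face of the bound enone, and the transient C9 centre from the endo orientation (C1=O under the diene). The step needs regioselectivity (C9 to C10, C6 to C5), which the C9 alkyl group (ortho rule under Lewis acid catalysis) and sterics should secure, since only the unsubstituted terminus C6 can reach the neopentyl β-carbon C5; the (E)-diene geometry keeps the s-cis conformer accessible.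

Step 5
Reactants: 9
Product: 11 4-[(1-H/4a-H/8a-CH3 all syn)-2,5,5,8a-tetramethyl-1,4,4a,5,6,7,8,8a-octahydronaphthalen-1-yl]butan-1-ol, via silyl ether hydrazone 10 (not isolated)
Conditions: N2H4·H2O, diethylene glycol, 130 °C; then KOH, 200 °C (water distilled off)
Reagents that add atoms: hydrazine, NN (its nitrogen is held only in intermediate 10 and leaves as N2)
Why: Wolff–Kishner reduction (Huang-Minlon procedure) should convert the hindered C1 ketone into CH2 without touching the unactivated alkene or the ring-fusion centres, while the hot hydroxide cleaves the silyl ether in the same operation.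

Step 6
Reactants: 11
Product: 12 4-[(4aR,8aS)-2,5,5,8a-tetramethyl-3,4,4a,5,6,7,8,8a-octahydronaphthalen-1-yl]butan-1-ol
Conditions: TsOH·H2O (20 mol%), PhMe, 80 °C
Reagents that add atoms: none
Why: Acid-catalysed alkene isomerisation through the tertiary C8 cation should end at the tetrasubstituted C8=C9 alkene, the thermodynamic position, erasing the C9 centre; hydroxyl capture would need a seven-membered ether and is disfavoured.

Step 7
Reactants: 12
Product: 13 4-[(4aR,8aS)-2,5,5,8a-tetramethyl-3,4,4a,5,6,7,8,8a-octahydronaphthalen-1-yl]butanal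
Conditions: Dess–Martin periodinane, CH2Cl2, 0 °C → rt
Reagents that add atoms: none
Why: Dess–Martin oxidation should take the primary alcohol to the aldehyde without over-oxidation and without attack on the tetrasubstituted alkene.

Step 8
Reactants: 14 4-bromofuran-2(5H)-one; 15 (2E)-3-(4,4,5,5-tetramethyl-1,3,2-dioxaborolan-2-yl)prop-2-enal
Product: 16 (2E)-3-(5-oxo-2,5-dihydrofuran-3-yl)prop-2-enal
Conditions: Pd(dppf)Cl2 (5 mol%), K2CO3, THF/H2O, 40 °C
Reagents that add atoms: none
Why: Suzuki–Miyaura coupling of the activated β-bromobutenolide with the (E)-alkenyl boronate should proceed with retention of alkene geometry.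

Step 9
Reactants: 13; 16
Product: 18 (2E,4E)-2-{2-[(4aR,8aS)-2,5,5,8a-tetramethyl-3,4,4a,5,6,7,8,8a-octahydronaphthalen-1-yl]ethyl}-5-(5-oxo-2,5-dihydrofuran-3-yl)penta-2,4-dienal, via Mannich adduct 17 (not isolated)
Conditions: pyrrolidine (20 mol%), PhCO2H (20 mol%), CH2Cl2, 0 °C → rt, 16 (1.5 equiv), slow addition of 13
Reagents that add atoms: pyrrolidine, C1CCNC1 (held only in intermediate 17 and released again)
Why: Amine/acid-catalysed crossed aldol condensation between the only α-CH2 aldehyde (13) and the enal 16, which has no α-CH2, should give after loss of pyrrolidine the 2-alkyl dienal in its thermodynamic (E)-form (CHO trans to C15), which is the geometry of the target.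

Step 10
Reactants: 18
Product: 19 4-[(1E,3E)-4-(hydroxymethyl)-6-[(4aR,8aS)-2,5,5,8a-tetramethyl-3,4,4a,5,6,7,8,8a-octahydronaphthalen-1-yl]hexa-1,3-dien-1-yl]furan-2(5H)-one (CNP0232848.3)
Conditions: NaBH4, CeCl3·7H2O, MeOH, −78 → −40 °C
Reagents that add atoms: none
Why: Luche reduction should reduce the aldehyde 1,2-selectively to the allylic alcohol and leave the butenolide lactone and the diene untouched.

Compound list
1 | isobutyraldehyde (2-methylpropanal) | CC(C)C=O | starting material
2 | ethyl vinyl ketone (pent-1-en-3-one) | CCC(=O)C=C | starting material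
3 | 2,2-dimethyl-5-oxoheptanal | CCC(=O)CCC(C)(C)C=O | intermediate
4 | 2,4,4-trimethylcyclohex-2-en-1-one | CC1=CC(C)(C)CCC1=O | intermediate
5 | 5-[(tert-butyldimethylsilyl)oxy]pentanal | O=CCCCCO[Si](C)(C)C(C)(C)C | starting material
6 | 2-(triphenylphosphoranylidene)propanal | CC(C=O)=P(c1ccccc1)(c1ccccc1)c1ccccc1 | starting material
7 | (2E)-7-[(tert-butyldimethylsilyl)oxy]-2-methylhept-2-enal | O=C/C(C)=C/CCCCO[Si](C)(C)C(C)(C)C | intermediate
8 | tert-butyldimethyl{[(5E)-6-methylocta-5,7-dien-1-yl]oxy}silane | C=C/C(C)=C/CCCCO[Si](C)(C)C(C)(C)C | intermediate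
9 | cis-fused Diels–Alder ketone, 8-{4-[(tert-butyldimethylsilyl)oxy]butyl}-4,4,7,8a-tetramethyl-3,4,4a,5,8,8a-hexahydronaphthalen-1(2H)-one, 4a-H, 8-H and 8a-CH3 on one face | CC(C)(C)[Si](C)(C)OCCCC[C@@H]1C(C)=CC[C@@H]2C(C)(C)CCC(=O)[C@]12C | intermediate
10 | C1 hydrazone of 9 (silyl ether intact) | CC(C)(C)[Si](C)(C)OCCCC[C@@H]1C(C)=CC[C@@H]2C(C)(C)CCC(=NN)[C@]12C | intermediate
11 | 4-[2,5,5,8a-tetramethyl-1,4,4a,5,6,7,8,8a-octahydronaphthalen-1-yl]butan-1-ol, cis-fused, 1-H, 4a-H and 8a-CH3 on one face | OCCCC[C@@H]1C(C)=CC[C@@H]2C(C)(C)CCC[C@]12C | intermediate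
12 | 4-[(4aR,8aS)-2,5,5,8a-tetramethyl-3,4,4a,5,6,7,8,8a-octahydronaphthalen-1-yl]butan-1-ol | CC1=C(CCCCO)[C@@]2(C)CCCC(C)(C)[C@H]2CC1 | intermediate
13 | 4-[(4aR,8aS)-2,5,5,8a-tetramethyl-3,4,4a,5,6,7,8,8a-octahydronaphthalen-1-yl]butanal | CC1=C(CCCC=O)[C@@]2(C)CCCC(C)(C)[C@H]2CC1 | intermediate
14 | 4-bromofuran-2(5H)-one | BrC1=CC(=O)OC1 | starting material
15 | (2E)-3-(4,4,5,5-tetramethyl-1,3,2-dioxaborolan-2-yl)prop-2-enal | O=C/C=C/B1OC(C)(C)C(C)(C)O1 | starting material
16 | (2E)-3-(5-oxo-2,5-dihydrofuran-3-yl)prop-2-enal | O=C/C=C/C1=CC(=O)OC1 | intermediate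
17 | Mannich adduct, 2-{2-[(4aR,8aS)-decalinyl]ethyl}-5-(5-oxo-2,5-dihydrofuran-3-yl)-3-(pyrrolidin-1-yl)pent-4-enal, mixture of epimers at C2 and C3 | CC1=C(CCC(C=O)C(/C=C/C2=CC(=O)OC2)N2CCCC2)[C@@]2(C)CCCC(C)(C)[C@H]2CC1 | intermediate
18 | (2E,4E)-2-{2-[(4aR,8aS)-2,5,5,8a-tetramethyl-3,4,4a,5,6,7,8,8a-octahydronaphthalen-1-yl]ethyl}-5-(5-oxo-2,5-dihydrofuran-3-yl)penta-2,4-dienal | CC1=C(CC/C(=C\C=C\C2=CC(=O)OC2)C=O)[C@@]2(C)CCCC(C)(C)[C@H]2CC1 | intermediate
19 | 4-[(1E,3E)-4-(hydroxymethyl)-6-[(4aR,8aS)-2,5,5,8a-tetramethyl-3,4,4a,5,6,7,8,8a-octahydronaphthalen-1-yl]hexa-1,3-dien-1-yl]furan-2(5H)-one (CNP0232848.3) | CC1=C(CC/C(=C\C=C\C2=CC(=O)OC2)CO)[C@@]2(C)CCCC(C)(C)[C@H]2CC1 | target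

Total step count: 10. Longest linear sequence: 8 steps (5 → 7 → 8 → 9 → 11 → 12 → 13 → 18 → 19; steps 2, 3, 4, 5, 6, 7, 9 and 10).

Steps most likely to fail

1. Step 4. The cycloaddition may be slow at the neopentyl β-carbon C5, so that the diene oligomerises on the Lewis acid first. Facial discrimination may also be weak, because the α-methyl enone lacks the α-C–H contact that normally fixes an enone on this catalyst. The fallback replaces catalyst control by an auxiliary-controlled ionic Diels–Alder reaction; it sets out from 4 and 8 and comes back at 9. Enone 4 is ketalised with (R,R)-hydrobenzoin (TsOH, PhH, Dean–Stark; the C4 quaternary centre blocks alkene migration) to give the chiral dioxolane, (4R,5R)-4,5-diphenyl-1,3-dioxolane spiro-ketal of 4, F1. Catalytic TMSOTf in CH2Cl2 at −78 °C should then promote the ionic Diels–Alder reaction of this enone ketal with 8, a far more reactive dienophile form, with the C2-symmetric diol differentiating the faces (the enantiomeric diol is used if the other face is preferred), to give the ketal adduct F2. PPTS in wet acetone should release ketone 9.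

2. Step 9. The aldehyde 13 may self-condense, or its amine-activated form may add in a conjugate (1,4) sense to 16 instead of to the carbonyl carbon. The fallback is a directed Mukaiyama aldol sequence; it sets out from 13 and comes back at 18. Aldehyde 13 is converted (TMSCl, Et3N, NaI, MeCN) into its trimethylsilyl enol ether F3, which adds 1,2 to 16 under BF3·OEt2 at −78 °C to give the β-hydroxy aldehyde F4 after aqueous work-up. Acid-catalysed dehydration (cat. TsOH, CH2Cl2) should then give the (E)-dienal 18.

3. Step 6. The C8 cation may be captured by the primary hydroxyl to give a cyclic ether, or the alkene migration may stop short of the tetrasubstituted position. The fallback masks the nucleophile; it sets out from 11 and comes back at 12. Alcohol 11 is acetylated (Ac2O, pyridine) to the acetate F5, isomerised under the same acid conditions to the C8=C9 acetate F6, and methanolysed (K2CO3, MeOH) to 12.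

Further compounds
F1 | step 4 | (2R,3R)-6,8,8-trimethyl-2,3-diphenyl-1,4-dioxaspiro[4.5]dec-6-ene (hydrobenzoin ketal of 4) | CC1=CC(C)(C)CCC12O[C@H](c1ccccc1)[C@@H](c1ccccc1)O2
F2 | step 4 | (R,R)-hydrobenzoin ketal of ketone 9 | CC(C)(C)[Si](C)(C)OCCCC[C@@H]1C(C)=CC[C@@H]2C(C)(C)CCC3(O[C@H](c4ccccc4)[C@@H](c4ccccc4)O3)[C@]12C
F3 | step 9 | trimethylsilyl enol ether of 13 (E/Z mixture) | CC1=C(CCC=CO[Si](C)(C)C)[C@@]2(C)CCCC(C)(C)[C@H]2CC1
F4 | step 9 | β-hydroxy aldehyde, 3-hydroxy-2-{2-[(4aR,8aS)-decalinyl]ethyl}-5-(5-oxo-2,5-dihydrofuran-3-yl)pent-4-enal (mixture of epimers) | CC1=C(CCC(C=O)C(O)/C=C/C2=CC(=O)OC2)[C@@]2(C)CCCC(C)(C)[C@H]2CC1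
F5 | step 6 | acetate of 11 | CC(=O)OCCCC[C@@H]1C(C)=CC[C@@H]2C(C)(C)CCC[C@]12C
F6 | step 6 | 4-[(4aR,8aS)-2,5,5,8a-tetramethyl-3,4,4a,5,6,7,8,8a-octahydronaphthalen-1-yl]butyl acetate | CC1=C(CCCCOC(C)=O)[C@@]2(C)CCCC(C)(C)[C@H]2CC1
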